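**Plan**
Retrosynthesis: cut the chromene ring of ring B back to an aryl 1,1-dimethylpropargyl ether, then cut four C–C bonds of ring A at once (alkenyl-ketene + siloxyethyne), then the enone C=C, the keto-phosphonate/arylpropyl C–C bond, the C2 extension of the ring-B aldehyde, the propargyl C–O bond and the aryl–prenyl bond.
Forward: ring B is bought as a bromocatechol aldehyde and dressed (prenyl, propargyl ether, TIPS, C3 iodide); the chain is joined by dianion alkylation and olefination; ring A is built de novo; the chromene closes last by a thermal Claisen cascade; fluoride ends the route.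
Enabling feature: ring A is a 4,6-dialkylresorcinol reading chain-C, C–O, CH, C–O, C(1,1-dimethylallyl), CH. A vinylketene supplies C–OH, chain-C, CH and the quaternary-substituted C; a terminal siloxyalkyne supplies C–OSi and the CH between the oxygens.
Stereochemistry: the target has no stereocentre; the (E)-enone set by the olefination is consumed in ring formation.

Key step: step 15

Remark: Kazinol K has no stereogenic centre and no stereogenic double bond, so the compound drawn is the only stereoisomer and no enantiocontrol is needed.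
Remark: the key-step product carries a free phenol on ring A; it is not silylated before the Claisen step, which is run at 130 °C for that reason.
Abbreviation: ArB = 4-[(2-methylbut-3-yn-2-yl)oxy]-2-(3-methylbut-2-en-1-yl)-5-[(triisopropylsilyl)oxy]phenyl.

**Route**

Step 1
Reactants: 1 2-bromo-4,5-dihydroxybenzaldehyde
Product: 2 2-bromo-4,5-bis[(tert-butyldimethylsilyl)oxy]benzaldehyde
Conditions: TBSCl (2.4 equiv), imidazole (5 equiv), DMF, 0 °C → rt
Reagents that add atoms: tert-butyldimethylsilyl chloride CC(C)(C)[Si](C)(C)Cl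
Why: Imidazole-promoted silylation of both phenols masks the catechol so that the palladium coupling that follows meets no free, chelating and oxidisable diol.

Step 2
Reactants: 2 2-bromo-4,5-bis[(tert-butyldimethylsilyl)oxy]benzaldehyde; 3 tributyl(3-methylbut-2-en-1-yl)stannane
Product: 4 4,5-bis[(tert-butyldimethylsilyl)oxy]-2-(3-methylbut-2-en-1-yl)benzaldehyde
Conditions: Pd(PPh3)4 (5 mol %), toluene, 100 °C
Reagents that add atoms: none
Why: Stille cross-coupling, in which oxidative addition is helped by the ortho formyl group and the allyl group is delivered through its unsubstituted CH2 terminus under neutral conditions that spare aldehyde and silyl ethers; it is done before any alkyne or propargyl ether is present.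

Step 3
Reactants: 4 4,5-bis[(tert-butyldimethylsilyl)oxy]-2-(3-methylbut-2-en-1-yl)benzaldehyde
Product: 5 4,5-dihydroxy-2-(3-methylbut-2-en-1-yl)benzaldehyde
Conditions: TBAF (2.2 equiv), AcOH (2.2 equiv), THF, 0 °C
Reagents that add atoms: none
Why: Fluoride cleavage of aryl silyl ethers, buffered with acetic acid so that the catechol is released as the neutral diol.

Step 4
Reactants: 5 4,5-dihydroxy-2-(3-methylbut-2-en-1-yl)benzaldehyde; 6 3-chloro-3-methylbut-1-yne
Product: 7 5-hydroxy-4-[(2-methylbut-3-yn-2-yl)oxy]-2-(3-methylbut-2-en-1-yl)benzaldehyde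
Conditions: 6 (1.2 equiv), DBU (1.3 equiv), CuCl2·2H2O (1 mol %), MeCN, 0 °C, argon
Reagents that add atoms: none
Why: Copper-catalysed propargylic etherification through a copper acetylide/allenylidene; the phenol para to the formyl group is by far the more acidic and is the one ionised, so it takes the tertiary propargyl group, and the bulky ether then shields the neighbouring OH from a second alkylation.

Step 5
Reactants: 7 5-hydroxy-4-[(2-methylbut-3-yn-2-yl)oxy]-2-(3-methylbut-2-en-1-yl)benzaldehyde
Product: 8 4-[(2-methylbut-3-yn-2-yl)oxy]-2-(3-methylbut-2-en-1-yl)-5-[(triisopropylsilyl)oxy]benzaldehyde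
Conditions: TIPSCl (1.3 equiv), imidazole (2.5 equiv), DMF, rt
Reagents that add atoms: triisopropylsilyl chloride CC(C)[Si](Cl)(C(C)C)C(C)C
Why: Standard phenol silylation; the TIPS ether withstands the carbanion chemistry ahead and later blocks the ortho position on this side of the propargyl ether.

Step 6
Reactants: 8 4-[(2-methylbut-3-yn-2-yl)oxy]-2-(3-methylbut-2-en-1-yl)-5-[(triisopropylsilyl)oxy]benzaldehyde; 9 (triphenylphosphoranylidene)acetaldehyde
Product: 10 (2E)-3-(ArB)prop-2-enal
Conditions: 9 (1.3 equiv), toluene, 80 °C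
Reagents that add atoms: none
Why: Wittig olefination with a stabilised formyl ylide gives the (E)-cinnamaldehyde by two-carbon homologation, the ylide being too weak a base to touch the alkyne C–H or the silyl ether.

Step 7
Reactants: 10 (2E)-3-(ArB)prop-2-enal
Product: 12 3-(ArB)propan-1-ol, via 3-(ArB)propanal 11 (not isolated)
Conditions: Hantzsch ester (1.2 equiv), Bn2NH2+ CF3CO2− (10 mol %), THF, rt; then MeOH, NaBH4, 0 °C
Reagents that add atoms: none
Why: Iminium-catalysed transfer hydrogenation reduces only the conjugated C=C of the enal (alkyne and prenyl alkene are not activated), and borohydride then reduces the saturated aldehyde in the same flask.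

Step 8
Reactants: 12 3-(ArB)propan-1-ol
Product: 13 1-iodo-3-(ArB)propane
Conditions: PPh3 (1.3 equiv), imidazole (1.5 equiv), I2 (1.3 equiv), CH2Cl2, 0 °C → rt
Reagents that add atoms: iodine II
Why: Appel-type iodination, an SN2 displacement of the alkoxyphosphonium ion by iodide under near-neutral conditions.

Step 9
Reactants: 13 1-iodo-3-(ArB)propane; 14 dimethyl (2-oxopropyl)phosphonate
Product: 16 dimethyl [6-(ArB)-2-oxohexyl]phosphonate, via phosphonate dianion 15 (not isolated)
Conditions: 14 (2.5 equiv), NaH, THF, 0 °C; n-BuLi, 0 °C; then 13, 0 °C → rt; sat. aq NH4Cl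
Reagents that add atoms: none
Why: γ-Alkylation of a β-keto phosphonate dianion, whose more basic terminal carbanion attacks the primary iodide; the dianion is in excess so that any proton taken from the alkyne C–H costs only reagent.

Step 10
Reactants: 17 2,2-dimethylbut-3-enoic acid
Product: 18 2,2-dimethylbut-3-en-1-ol
Conditions: LiAlH4, Et2O, 0 °C → reflux; Fieser work-up
Reagents that add atoms: none
Why: Hydride reduction of a carboxylic acid to the primary alcohol; the isolated vinyl group is inert.

Step 11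
Reactants: 18 2,2-dimethylbut-3-en-1-ol
Product: 19 2,2-dimethylbut-3-enal
Conditions: Dess–Martin periodinane, CH2Cl2, 0 °C → rt; washed (aq NaHCO3/Na2S2O3), dried solution used directly
Reagents that add atoms: none
Why: Dess–Martin oxidation gives the non-enolisable aldehyde, which is carried on as a solution because it is volatile.

Step 12
Reactants: 16 dimethyl [6-(ArB)-2-oxohexyl]phosphonate; 19 2,2-dimethylbut-3-enal
Product: 20 (6E)-1-(ArB)-8,8-dimethyldeca-6,9-dien-5-one
Conditions: 19 (2 equiv), LiCl, i-Pr2NEt, MeCN, rt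
Reagents that add atoms: none
Why: Horner–Wadsworth–Emmons olefination under Masamune–Roush conditions joins the halves and gives the (E)-enone, the quaternary substituent disfavouring the cis oxaphosphetane.

Step 13
Reactants: 20 (6E)-1-(ArB)-8,8-dimethyldeca-6,9-dien-5-one
Product: 23 (6E)-1-(ArB)-4-diazo-8,8-dimethyldeca-6,9-dien-5-one, via lithium enolate 21 (not isolated), via trifluoroacetyl ketone 22 (not isolated)
Conditions: LiHMDS (1.1 equiv), THF, −78 °C; CF3CO2CH2CF3 (1.2 equiv), −78 °C; dilute aq HCl work-up, crude 22 taken up at once in MeCN; MsN3 (1.5 equiv), Et3N (1.5 equiv), H2O (1 equiv), rt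
Reagents that add atoms: methanesulfonyl azide CS(=O)(=O)N=[N+]=[N-]; 2,2,2-trifluoroethyl trifluoroacetate O=C(OCC(F)(F)F)C(F)(F)F (its CF3CO group is present only in 22)
Why: Deacylative (detrifluoroacetylative) diazo transfer: the α′-CH2 is the only enolisable position (the γ-carbon is quaternary), its enolate is trifluoroacetylated, and the activated 1,3-dicarbonyl takes the diazo group from the sulfonyl azide with loss of the trifluoroacetyl group.

Step 14
Reactants: 24 ethyl dibromoacetate
Product: 26 (ethynyloxy)triisopropylsilane, via lithium ethynolate 25 (not isolated)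
Conditions: t-BuLi (4.1 equiv), THF, −78 → 0 °C; then TIPSOTf (2.1 equiv), −78 °C → rt; distillation
Reagents that add atoms: triisopropylsilyl trifluoromethanesulfonate CC(C)[Si](OS(=O)(=O)C(F)(F)F)(C(C)C)C(C)C
Why: Ynolate formation from an α,α-dibromo ester by two bromine–lithium exchanges and loss of ethoxide from the ester dianion, followed by O-silylation, the bulky silyl triflate reacting at oxygen to give a distillable TIPS ynol ether.

Step 15
Reactants: 23 (6E)-1-(ArB)-4-diazo-8,8-dimethyldeca-6,9-dien-5-one; 26 (ethynyloxy)triisopropylsilane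
Product: 31 4-[3-(ArB)propyl]-2-(2-methylbut-3-en-2-yl)-5-[(triisopropylsilyl)oxy]phenol, via vinylketene 27 (not isolated), via vinylcyclobutenone 28 (not isolated), via dienylketene 29 (not isolated), via cyclohexadienone 30 (not isolated)
Conditions: 26 (2.5 equiv), degassed ClCH2CH2Cl (0.05 M), hν (300 nm lamps, Pyrex), rt until 23 is consumed; then 80 °C, 3 h
Reagents that add atoms: none
Why: Excitation of the diazo enone expels N2 with 1,2-shift of the alkenyl group (photochemical Wolff rearrangement) to give vinylketene 27, whose ketene C=C adds to the polarised siloxyalkyne in a [2+2] cycloaddition (alkyne CH carbon to the ketene carbonyl carbon, O-bearing carbon to the ketene α-carbon) to give cyclobutenone 28. Light or the final warming opens 28 by conrotatory 4π electrocyclic cleavage of the C(=O)–C(quaternary) bond to dienylketene 29, and ring A then closes by a thermal disrotatory 6π electrocyclisation that joins the ketene carbon to the alkene carbon bearing the 1,1-dimethylallyl group; enolisation of dienone 30 gives the phenol. The closest known reaction is the Danheiser benzannulation in its α-diazo ketone (photo-Wolff) form with trialkylsilyloxyalkynes. No stereocentre results, since the sp3 carbons of 28 and 30 are lost again on ring opening and aromatisation. The step needs the [2+2] regiochemistry, which the oxygen-polarised alkyne dictates and which places OTIPS next to the chain, OH next to the 1,1-dimethylallyl group and H between the two oxygens, and it needs the Wolff shift to outrun 1,2-hydride shift and di-π-methane chemistry, which the s-Z diazo ketone geometry and Pyrex-filtered light absorbed only by the diazo enone chromophore favour. Ring opening of 28 with the alkenyl group turned outward is reversible, so all material funnels through the cyclisable isomer 29.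

Step 16
Reactants: 31 4-[3-(ArB)propyl]-2-(2-methylbut-3-en-2-yl)-5-[(triisopropylsilyl)oxy]phenol
Product: 34 4-{3-[2,2-dimethyl-5-(3-methylbut-2-en-1-yl)-8-[(triisopropylsilyl)oxy]-2H-chromen-6-yl]propyl}-2-(2-methylbut-3-en-2-yl)-5-[(triisopropylsilyl)oxy]phenol, via allenylphenol 32 (not isolated), via quinone methide 33 (not isolated)
Conditions: degassed o-xylene, 130 °C, sealed tube
Reagents that add atoms: none
Why: Aromatic propargyl Claisen rearrangement to the only free ortho position (the other carries OTIPS), then enolisation, 1,5-hydrogen shift and oxa-6π electrocyclisation close the 2,2-dimethylchromene, at a temperature below that at which the ortho-(1,1-dimethylallyl)phenol of ring A would isomerise.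

Step 17
Reactants: 34 chromene bis-TIPS ether (name as in step 16)
Product: 35 Kazinol K, 4-{3-[8-hydroxy-2,2-dimethyl-5-(3-methylbut-2-en-1-yl)-2H-chromen-6-yl]propyl}-6-(2-methylbut-3-en-2-yl)benzene-1,3-diol
Conditions: TBAF (2.5 equiv), AcOH (2.5 equiv), degassed THF, 0 °C
Reagents that add atoms: none
Why: Fluoride cleavage of the two aryl silyl ethers, buffered so that the electron-rich phenols are not exposed as phenoxides to base or air and the acid-sensitive allyl and chromene groups see no strong acid.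

**Compound list**
1 | 2-bromo-4,5-dihydroxybenzaldehyde | O=Cc1cc(O)c(O)cc1Br | starting material
2 | 2-bromo-4,5-bis[(tert-butyldimethylsilyl)oxy]benzaldehyde | O=Cc1cc(O[Si](C)(C)C(C)(C)C)c(O[Si](C)(C)C(C)(C)C)cc1Br | intermediate
3 | tributyl(3-methylbut-2-en-1-yl)stannane | CCCC[Sn](CCCC)(CCCC)CC=C(C)C | starting material
4 | 4,5-bis[(tert-butyldimethylsilyl)oxy]-2-(3-methylbut-2-en-1-yl)benzaldehyde | O=Cc1cc(O[Si](C)(C)C(C)(C)C)c(O[Si](C)(C)C(C)(C)C)cc1CC=C(C)C | intermediate
5 | 4,5-dihydroxy-2-(3-methylbut-2-en-1-yl)benzaldehyde | O=Cc1cc(O)c(O)cc1CC=C(C)C | intermediate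
6 | 3-chloro-3-methylbut-1-yne | C#CC(C)(C)Cl | starting material
7 | 5-hydroxy-4-[(2-methylbut-3-yn-2-yl)oxy]-2-(3-methylbut-2-en-1-yl)benzaldehyde | O=Cc1cc(O)c(OC(C)(C)C#C)cc1CC=C(C)C | intermediate
8 | 4-[(2-methylbut-3-yn-2-yl)oxy]-2-(3-methylbut-2-en-1-yl)-5-[(triisopropylsilyl)oxy]benzaldehyde (ArB–CHO) | O=Cc1cc(O[Si](C(C)C)(C(C)C)C(C)C)c(OC(C)(C)C#C)cc1CC=C(C)C | intermediate
9 | (triphenylphosphoranylidene)acetaldehyde | O=CC=P(c1ccccc1)(c1ccccc1)c1ccccc1 | starting material
10 | (2E)-3-(ArB)prop-2-enal | O=C/C=C/c1cc(O[Si](C(C)C)(C(C)C)C(C)C)c(OC(C)(C)C#C)cc1CC=C(C)C | intermediate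
11 | 3-(ArB)propanal | O=CCCc1cc(O[Si](C(C)C)(C(C)C)C(C)C)c(OC(C)(C)C#C)cc1CC=C(C)C | intermediate (not isolated)
12 | 3-(ArB)propan-1-ol | OCCCc1cc(O[Si](C(C)C)(C(C)C)C(C)C)c(OC(C)(C)C#C)cc1CC=C(C)C | intermediate
13 | 1-iodo-3-(ArB)propane | ICCCc1cc(O[Si](C(C)C)(C(C)C)C(C)C)c(OC(C)(C)C#C)cc1CC=C(C)C | intermediate
14 | dimethyl (2-oxopropyl)phosphonate | CC(=O)CP(=O)(OC)OC | starting material
15 | sodium lithium 1,3-dianion of dimethyl (2-oxopropyl)phosphonate | [Na+].[Li+].[CH2-]C(=O)[CH-]P(=O)(OC)OC | intermediate (not isolated)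
16 | dimethyl [6-(ArB)-2-oxohexyl]phosphonate | COP(=O)(CC(=O)CCCCc1cc(O[Si](C(C)C)(C(C)C)C(C)C)c(OC(C)(C)C#C)cc1CC=C(C)C)OC | intermediate
17 | 2,2-dimethylbut-3-enoic acid | C=CC(C)(C)C(=O)O | starting material
18 | 2,2-dimethylbut-3-en-1-ol | C=CC(C)(C)CO | intermediate
19 | 2,2-dimethylbut-3-enal | C=CC(C)(C)C=O | intermediate
20 | (6E)-1-(ArB)-8,8-dimethyldeca-6,9-dien-5-one | C=CC(C)(C)/C=C/C(=O)CCCCc1cc(O[Si](C(C)C)(C(C)C)C(C)C)c(OC(C)(C)C#C)cc1CC=C(C)C | intermediate
21 | lithium C4–C5 enolate of 20 (enolate geometry not defined) | [Li+].C=CC(C)(C)/C=C/C([O-])=CCCCc1cc(O[Si](C(C)C)(C(C)C)C(C)C)c(OC(C)(C)C#C)cc1CC=C(C)C | intermediate (not isolated)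
22 | (6E)-1-(ArB)-8,8-dimethyl-4-(trifluoroacetyl)deca-6,9-dien-5-one (racemic, largely enolised) | C=CC(C)(C)/C=C/C(=O)C(CCCc1cc(O[Si](C(C)C)(C(C)C)C(C)C)c(OC(C)(C)C#C)cc1CC=C(C)C)C(=O)C(F)(F)F | intermediate (not isolated)
23 | (6E)-1-(ArB)-4-diazo-8,8-dimethyldeca-6,9-dien-5-one | C=CC(C)(C)/C=C/C(=O)C(=[N+]=[N-])CCCc1cc(O[Si](C(C)C)(C(C)C)C(C)C)c(OC(C)(C)C#C)cc1CC=C(C)C | intermediate (key-step precursor)
24 | ethyl dibromoacetate | CCOC(=O)C(Br)Br | starting material
25 | lithium ethynolate | [Li+].[O-]C#C | intermediate (not isolated)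
26 | (ethynyloxy)triisopropylsilane (triisopropylsiloxyethyne) | C#CO[Si](C(C)C)(C(C)C)C(C)C | intermediate
27 | (3E)-2-[3-(ArB)propyl]-5,5-dimethylhepta-1,3,6-trien-1-one (vinylketene) | C=CC(C)(C)/C=C/C(=C=O)CCCc1cc(O[Si](C(C)C)(C(C)C)C(C)C)c(OC(C)(C)C#C)cc1CC=C(C)C | intermediate (not isolated)
28 | 4-[3-(ArB)propyl]-4-[(1E)-3,3-dimethylpenta-1,4-dien-1-yl]-3-[(triisopropylsilyl)oxy]cyclobut-2-en-1-one (racemic) | C=CC(C)(C)/C=C/C1(CCCc2cc(O[Si](C(C)C)(C(C)C)C(C)C)c(OC(C)(C)C#C)cc2CC=C(C)C)C(=O)C=C1O[Si](C(C)C)(C(C)C)C(C)C | intermediate (not isolated)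
29 | (3E,5E)-4-[3-(ArB)propyl]-7,7-dimethyl-3-[(triisopropylsilyl)oxy]nona-1,3,5,8-tetraen-1-one (ketenyl and dienyl arms cis) | O=C=C/C(O[Si](C(C)C)(C(C)C)C(C)C)=C(CCCc1cc(O[Si](C(C)C)(C(C)C)C(C)C)c(OC(C)(C)C#C)cc1CC=C(C)C)\C=C\C(C)(C)C=C | intermediate (not isolated)
30 | 4-[3-(ArB)propyl]-6-(2-methylbut-3-en-2-yl)-3-[(triisopropylsilyl)oxy]cyclohexa-2,4-dien-1-one (racemic) | O=C1C=C(O[Si](C(C)C)(C(C)C)C(C)C)C(CCCc2cc(O[Si](C(C)C)(C(C)C)C(C)C)c(OC(C)(C)C#C)cc2CC=C(C)C)=CC1C(C)(C)C=C | intermediate (not isolated)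
31 | 4-[3-(ArB)propyl]-2-(2-methylbut-3-en-2-yl)-5-[(triisopropylsilyl)oxy]phenol | C=CC(C)(C)c1cc(CCCc2cc(O[Si](C(C)C)(C(C)C)C(C)C)c(OC(C)(C)C#C)cc2CC=C(C)C)c(O[Si](C(C)C)(C(C)C)C(C)C)cc1O | intermediate (key-step product)
32 | allenyl phenol: 31 with the propargyl ether replaced by a free OH and a 3-methylbuta-1,2-dien-1-yl group on the adjacent ring-B carbon | C=CC(C)(C)c1cc(CCCc2cc(O[Si](C(C)C)(C(C)C)C(C)C)c(O)c(C=C=C(C)C)c2CC=C(C)C)c(O[Si](C(C)C)(C(C)C)C(C)C)cc1O | intermediate (not isolated)
33 | ortho-quinone methide: ring B as 6-(3-methylbut-2-en-1-ylidene)cyclohexa-2,4-dien-1-one (exocyclic alkene geometry not defined) | C=CC(C)(C)c1cc(CCCC2=C(CC=C(C)C)C(=CC=C(C)C)C(=O)C(O[Si](C(C)C)(C(C)C)C(C)C)=C2)c(O[Si](C(C)C)(C(C)C)C(C)C)cc1O | intermediate (not isolated)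
34 | 4-{3-[2,2-dimethyl-5-(3-methylbut-2-en-1-yl)-8-[(triisopropylsilyl)oxy]-2H-chromen-6-yl]propyl}-2-(2-methylbut-3-en-2-yl)-5-[(triisopropylsilyl)oxy]phenol | C=CC(C)(C)c1cc(CCCc2cc(O[Si](C(C)C)(C(C)C)C(C)C)c3c(c2CC=C(C)C)C=CC(C)(C)O3)c(O[Si](C(C)C)(C(C)C)C(C)C)cc1O | intermediate
35 | Kazinol K | C=CC(C)(C)c1cc(CCCc2cc(O)c3c(c2CC=C(C)C)C=CC(C)(C)O3)c(O)cc1O | target

**Summary**
Total step count: 17.
Longest linear sequence: 14 steps (1–9, 12, 13, 15, 16, 17) from compound 1; steps 10–11 and step 14 are side branches.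

Steps most likely to fail:

1. Step 15. The keto-carbene formed when N2 leaves the s-E conformer can undergo 1,2-hydride shift from the neighbouring CH2, giving a cross-conjugated dienone and no ketene. Prolonged irradiation may also degrade the cyclobutenone or the phenol. The fallback makes the same vinylketene thermally and without a carbene, setting out from iodide 13. Alkylation of sodio tert-butyl diethylphosphonoacetate with 13 (NaH, DMF) should give tert-butyl 2-(diethoxyphosphoryl)-5-(ArB)pentanoate F1. Its Horner–Wadsworth–Emmons reaction (NaH, THF) with 3,3-dimethylpent-4-enal F2 (DIBAL-H reduction of commercial methyl 3,3-dimethylpent-4-enoate, −78 °C) should give tert-butyl 2-[3-(ArB)propyl]-5,5-dimethylhepta-2,6-dienoate F3, either alkene geometry being usable. TMSOTf/2,6-lutidine should cleave the tert-butyl ester to 2-[3-(ArB)propyl]-5,5-dimethylhepta-2,6-dienoic acid F4 without harming the aryl silyl ether. Ghosez's reagent should then give 2-[3-(ArB)propyl]-5,5-dimethylhepta-2,6-dienoyl chloride F5 without releasing HCl. Slow addition of Et3N to F5 and 26 in toluene at 80 °C should cause 1,4-dehydrochlorination (γ-deprotonation) to vinylketene 27, which passes through 28, 29 and 30 thermally. The route is rejoined at 31.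

2. Step 14. t-BuLi may remove the acidic α-proton of 24 in place of bromine–lithium exchange, which leads to bromo-ynolate and dianion mixtures. The small parent ynolate may also be silylated at carbon (silylketene) in place of oxygen. The fallback reaches the ynolate by oxidation and does not use 24. It consumes no intermediate of the route: acetylene replaces 24 as the carbon source. Monolithium acetylide (acetylene, n-BuLi, THF, −78 °C) is treated with lithium tert-butyl peroxide (anhydrous t-BuOOH, LiHMDS) between −78 and −20 °C, which transfers oxygen to the acetylide carbon. The fallback comes back at lithium ethynolate 25, which is silylated with TIPSOTf to 26 as before.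

3. Step 4. The etherification may run on to the bis-ether, may take place in part at the meta oxygen, or may be upset by copper-mediated oxidation of the free catechol. The fallback sets out from 5 and fixes the regiochemistry by desilylation, not by alkylation. TIPSCl (2.4 equiv)/imidazole should give 4,5-bis[(triisopropylsilyl)oxy]-2-(3-methylbut-2-en-1-yl)benzaldehyde F6. Brief K2CO3/MeOH at 0 °C should remove only the silyl group para to the formyl group, whose phenoxide is much the better leaving group, to give 4-hydroxy-2-(3-methylbut-2-en-1-yl)-5-[(triisopropylsilyl)oxy]benzaldehyde F7. Propargylation of this single free phenol with 6 (DBU, cat. CuCl2, MeCN, 0 °C) comes back to the route at 8.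

**Further compounds**
F1 | step 15 | tert-butyl 2-(diethoxyphosphoryl)-5-(ArB)pentanoate (racemic) | CCOP(=O)(OCC)C(CCCc1cc(O[Si](C(C)C)(C(C)C)C(C)C)c(OC(C)(C)C#C)cc1CC=C(C)C)C(=O)OC(C)(C)C
F2 | step 15 | 3,3-dimethylpent-4-enal | C=CC(C)(C)CC=O
F3 | step 15 | tert-butyl 2-[3-(ArB)propyl]-5,5-dimethylhepta-2,6-dienoate (E/Z mixture) | C=CC(C)(C)CC=C(CCCc1cc(O[Si](C(C)C)(C(C)C)C(C)C)c(OC(C)(C)C#C)cc1CC=C(C)C)C(=O)OC(C)(C)C
F4 | step 15 | 2-[3-(ArB)propyl]-5,5-dimethylhepta-2,6-dienoic acid (E/Z mixture) | C=CC(C)(C)CC=C(CCCc1cc(O[Si](C(C)C)(C(C)C)C(C)C)c(OC(C)(C)C#C)cc1CC=C(C)C)C(=O)O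
F5 | step 15 | 2-[3-(ArB)propyl]-5,5-dimethylhepta-2,6-dienoyl chloride (E/Z mixture) | C=CC(C)(C)CC=C(CCCc1cc(O[Si](C(C)C)(C(C)C)C(C)C)c(OC(C)(C)C#C)cc1CC=C(C)C)C(=O)Cl
F0 | step 14 | none | none
F6 | step 4 | 4,5-bis[(triisopropylsilyl)oxy]-2-(3-methylbut-2-en-1-yl)benzaldehyde | O=Cc1cc(O[Si](C(C)C)(C(C)C)C(C)C)c(O[Si](C(C)C)(C(C)C)C(C)C)cc1CC=C(C)C
F7 | step 4 | 4-hydroxy-2-(3-methylbut-2-en-1-yl)-5-[(triisopropylsilyl)oxy]benzaldehyde | O=Cc1cc(O[Si](C(C)C)(C(C)C)C(C)C)c(O)cc1CC=C(C)C
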